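## Retrosynthetic overview

1. The two esters go on last: the C9 senecioate by Steglich esterification, the C3 tiglate by Mitsunobu inversion of a 3β-alcohol. The C3 oxygen comes from the C3=C4 alkene of a cis-decalin ketone (epoxidation, Meinwald shift, hydride).
2. Ring B (C5–C6–C7–C8–C9–C10) is disconnected at C5–C6 by an anionic oxy-Cope transform. The enabling feature is the C8 ketone, which with C7, C6, the quaternary C5 and the ring-A atoms C4 and C3 forms a δ,ε-unsaturated ketone retron, C8(=O)–C7–C6–C5–C4=C3, across a cis C5–C10 ring fusion. Reconnecting C3–C8 gives a 2-dienylbicyclo[2.2.2]oct-5-en-2-ol.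
3. The cage comes from dearomatization: 2-methoxy-4,5-dimethylphenol → masked o-benzoquinone → Diels–Alder with an ethylene equivalent → meso 2,3-dione, desymmetrized by CBS reduction. C6, C7 and C11–C13 arrive as a Shapiro-derived dienyllithium.
4. Ring order: the six-membered carbocycle that becomes ring A (arene → cage) first, ring B last, closed by the rearrangement.

Key step: step 11

Remark: the decalins carry eremophilane numbering (ring A: C1–C5, C10; ring B: C5–C10; isopropenyl C11–C13; C14 on C5; C15 on C4), and β is the face of the C5 methyl group. The target is then the 3α-tigloyloxy-9β-senecioyloxy-4β,5β-dimethyl-7β-isopropenyl-10βH compound. Step 5 is written for the CBS catalyst enantiomer that gives 10; the sense of induction is to be confirmed on the first run.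

## Route

Step 1
Reactants: 1 3,4-dimethylanisole
Product: 4 2-methoxy-4,5-dimethylphenol, via aryllithium 2 (not isolated), via lithium aryltrimethoxyborate 3 (not isolated)
Conditions: n-BuLi, TMEDA, Et2O, 0 °C → rt; B(OMe)3, −78 °C → rt; 30% aq H2O2, 0 °C → rt
Reagents that add atoms: hydrogen peroxide, OO
Why: Directed ortho-metalation of the anisole should occur at the ortho position that is not flanked by a methyl group, and borylation/oxidation then replaces lithium by hydroxyl at that carbon.

Step 2
Reactants: 4 2-methoxy-4,5-dimethylphenol; 5 phenyl vinyl sulfide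
Product: 7 rac-3,3-dimethoxy-5,6-dimethyl-7-(phenylsulfanyl)bicyclo[2.2.2]oct-5-en-2-one, via masked o-benzoquinone 6 (not isolated)
Conditions: PhI(OAc)2, MeOH, 5 (5 equiv), 0 °C → rt
Reagents that add atoms: methanol, CO
Why: Oxidative dearomatization of the guaiacol in methanol gives the o-quinone monoketal 6, whose electron-poor diene (C2–C5) should undergo an inverse-demand Diels–Alder reaction with the vinyl sulfide to one regioisomer of the racemic cage; the sulfide stereocenter is removed in step 3.

Step 3
Reactants: 7 rac-3,3-dimethoxy-5,6-dimethyl-7-(phenylsulfanyl)bicyclo[2.2.2]oct-5-en-2-one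
Product: 8 rac-(1R,4S)-3,3-dimethoxy-5,6-dimethylbicyclo[2.2.2]oct-5-en-2-one
Conditions: Raney Ni (W-2, aged in acetone), acetone/EtOH, rt
Reagents that add atoms: none
Why: Raney nickel desulfurization cleaves the C–S bond, so the vinyl sulfide has served as an ethylene equivalent, and the acetone-deactivated metal should spare the tetrasubstituted alkene and the ketone.

Step 4
Reactants: 8 rac-(1R,4S)-3,3-dimethoxy-5,6-dimethylbicyclo[2.2.2]oct-5-en-2-one
Product: 9 meso-(1R,4S)-5,6-dimethylbicyclo[2.2.2]oct-5-ene-2,3-dione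
Conditions: 3 M aq HCl, THF, 45 °C
Reagents that add atoms: water, O
Why: Acid-catalysed ketal hydrolysis gives a 1,2-diketone that cannot enolize (both α-carbons are bridgeheads) and has a mirror plane, so the racemic stage ends in one meso compound.

Step 5
Reactants: 9 meso-(1R,4S)-5,6-dimethylbicyclo[2.2.2]oct-5-ene-2,3-dione
Product: 10 (1R,3S,4S)-3-hydroxy-5,6-dimethylbicyclo[2.2.2]oct-5-en-2-one
Conditions: 2-methyl-CBS-oxazaborolidine (0.2 equiv, handedness selected for 10), catecholborane (1.05 equiv), toluene, −78 °C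
Reagents that add atoms: none
Why: Corey–Bakshi–Shibata reduction should desymmetrize the meso diketone, because hydride goes to the open alkene-bridge face of the one carbonyl whose catalyst-preferred face is that face, which sets the carbinol carbon as S and with it the absolute configuration of the cage (later C10, C5 and C9).

Step 6
Reactants: 11 3-methylbut-3-en-2-one
Product: 12 (E)-N'-(3-methylbut-3-en-2-ylidene)-2,4,6-tri(propan-2-yl)benzenesulfonohydrazide
Conditions: 2,4,6-triisopropylbenzenesulfonohydrazide, MeOH, cat. HCl, 0 °C → rt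
Reagents that add atoms: 2,4,6-triisopropylbenzenesulfonohydrazide, CC(C)c1cc(C(C)C)c(S(=O)(=O)NN)c(C(C)C)c1
Why: Condensation of the methyl ketone with the sulfonyl hydrazide gives the trisylhydrazone needed for a Shapiro reaction.

Step 7
Reactants: 10 (1R,3S,4S)-3-hydroxy-5,6-dimethylbicyclo[2.2.2]oct-5-en-2-one; 12 (E)-N'-(3-methylbut-3-en-2-ylidene)-2,4,6-tri(propan-2-yl)benzenesulfonohydrazide
Product: 14 (1R,2S,3S,4S)-5,6-dimethyl-2-(3-methylbuta-1,3-dien-2-yl)bicyclo[2.2.2]oct-5-ene-2,3-diol, via dienyllithium 13 (not isolated)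
Conditions: 12 (2.6 equiv), n-BuLi (5.3 equiv), THF, −78 → 0 °C; then 10, −78 → −40 °C; H2O
Reagents that add atoms: none
Why: The Shapiro reaction gives dienyllithium 13, which after deprotonating the hydroxyl should add to the ketone from the alkene-bridge face (the open face of bicyclo[2.2.2]oct-5-en-2-ones and the face anti to the chelated lithium alkoxide), placing the dienyl group syn to the C5=C6 bridge as the oxy-Cope rearrangement requires.

Step 8
Reactants: 14 (1R,2S,3S,4S)-5,6-dimethyl-2-(3-methylbuta-1,3-dien-2-yl)bicyclo[2.2.2]oct-5-ene-2,3-diol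
Product: 15 (1S,3S,4R)-3-hydroxy-5,6-dimethyl-3-(3-methylbuta-1,3-dien-2-yl)bicyclo[2.2.2]oct-5-en-2-one
Conditions: IBX, DMSO, rt
Reagents that add atoms: none
Why: IBX oxidizes the secondary alcohol of a 1,2-diol to the ketone without C–C cleavage and leaves the tertiary carbinol alone, which erases the provisional carbinol centre so that it can be reset with the opposite configuration.

Step 9
Reactants: 15 (1S,3S,4R)-3-hydroxy-5,6-dimethyl-3-(3-methylbuta-1,3-dien-2-yl)bicyclo[2.2.2]oct-5-en-2-one
Product: 16 (1R,2S,3R,4S)-5,6-dimethyl-2-(3-methylbuta-1,3-dien-2-yl)bicyclo[2.2.2]oct-5-ene-2,3-diol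
Conditions: Me4NBH(OAc)3, MeCN/AcOH (1:1), −30 → 0 °C
Reagents that add atoms: none
Why: Hydroxyl-directed triacetoxyborohydride reduction delivers hydride from the ethano face (where the tertiary hydroxyl binds boron, while the dienyl group shields the alkene face), giving the trans-diol whose secondary oxygen lies on the alkene-bridge face, the configuration that becomes 9β (R) in the target.

Step 10
Reactants: 16 (1R,2S,3R,4S)-5,6-dimethyl-2-(3-methylbuta-1,3-dien-2-yl)bicyclo[2.2.2]oct-5-ene-2,3-diol
Product: 17 (1R,2S,3R,4S)-3-{[tert-butyl(dimethyl)silyl]oxy}-5,6-dimethyl-2-(3-methylbuta-1,3-dien-2-yl)bicyclo[2.2.2]oct-5-en-2-ol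
Conditions: TBSOTf (1.1 equiv), 2,6-lutidine, CH2Cl2, −78 °C
Reagents that add atoms: tert-butyldimethylsilyl trifluoromethanesulfonate, CC(C)(C)[Si](C)(C)OS(=O)(=O)C(F)(F)F
Why: Low-temperature silylation with the silyl triflate should be selective for the secondary over the tertiary hydroxyl, and the resulting alkoxy group sits where the 3,3-dialkoxy analogues of this rearrangement already carry one.

Step 11
Reactants: 17 (1R,2S,3R,4S)-3-{[tert-butyl(dimethyl)silyl]oxy}-5,6-dimethyl-2-(3-methylbuta-1,3-dien-2-yl)bicyclo[2.2.2]oct-5-en-2-ol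
Product: 20 9β-{[tert-butyl(dimethyl)silyl]oxy}-10βH-eremophila-3,11-dien-8-one, via potassium alkoxide 18 (not isolated), via potassium dienolate 19 (not isolated)
Conditions: KH, 18-crown-6, THF, 0 °C → rt; AcOH, THF, −78 °C
Reagents that add atoms: none
Why: Deprotonation gives alkoxide 18, in which the cage holds the 1,5-diene C6=C7–C8(O−)–C3–C4=C5 in a boat array, so the anionic oxy-Cope rearrangement ([3,3]-sigmatropic shift) should break the strained C3–C8 bond and form C5–C6 to release dienolate 19. The closest known reaction type is the anionic oxy-Cope rearrangement of 2-alkenylbicyclo[2.2.2]oct-5-en-2-ols to cis-decalin enolates. Ring B (C5–C6–C7–C8–C9–C10) is closed by this suprafacial [3,3] shift through a boat transition state, while the former cage ring (C3, C4, C5, C10, C1, C2) survives as ring A with the C3=C4 alkene. The quaternary C5 is controlled by the cage, since C6 can only reach the face of C4=C5 that looks at the C8–C9 bridge, which makes C5–C6 cis to C10–C9 and the C5 methyl cis to H10; C9 and C10 pass through unchanged. C7 is set on protonation, where a chair-like α-face protonation gives the 7β-isopropenyl ketone, which is also by far the more stable epimer (C5 methyl, isopropenyl and silyloxy all equatorial on ring B), so a 7-epimer could be equilibrated to it through the enol. The step needs the dienyl group syn to the alkene bridge (secured in step 7) and α- rather than γ-protonation of the dienolate (secured by the fast low-temperature acetic acid quench), which keeps the C11 alkene out of conjugation.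

Step 12
Reactants: 20 9β-{[tert-butyl(dimethyl)silyl]oxy}-10βH-eremophila-3,11-dien-8-one
Product: 21 9β-{[tert-butyl(dimethyl)silyl]oxy}-3β,4β-epoxy-10βH-eremophil-11-en-8-one
Conditions: mCPBA (1.1 equiv), NaHCO3, CH2Cl2, −20 → 0 °C
Reagents that add atoms: 3-chloroperoxybenzoic acid, O=C(OO)c1cccc(Cl)c1
Why: Prilezhaev epoxidation should prefer the more electron-rich trisubstituted ring alkene over the 1,1-disubstituted isopropenyl group, and the face of attack is not critical because C3 and C4 are reset in steps 13 to 15 (the β-epoxide is drawn).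

Step 13
Reactants: 21 9β-{[tert-butyl(dimethyl)silyl]oxy}-3β,4β-epoxy-10βH-eremophil-11-en-8-one
Product: 22 9β-{[tert-butyl(dimethyl)silyl]oxy}-10βH-eremophil-11-ene-3,8-dione
Conditions: LiClO4 (5 M in Et2O), rt
Reagents that add atoms: none
Why: The Lewis-acid-promoted Meinwald rearrangement opens the epoxide at the tertiary C4 and shifts the C3 hydride to C4 to give the C3 ketone (ring contraction would build two adjacent quaternary carbons), and C4 ends, directly or by enol equilibration, as the equatorial 4β-methyl epimer cis to the C5 methyl.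

Step 14
Reactants: 22 9β-{[tert-butyl(dimethyl)silyl]oxy}-10βH-eremophil-11-ene-3,8-dione
Product: 23 9β-{[tert-butyl(dimethyl)silyl]oxy}-3β-hydroxy-10βH-eremophil-11-en-8-one
Conditions: LiBH(s-Bu)3 (1.05 equiv), THF, −78 °C
Reagents that add atoms: none
Why: The bulky borohydride should reduce only the less hindered C3 ketone (C8 is flanked by two substituted carbons) and attack it along the equatorial α trajectory, away from the syn-axial C5 methyl, to give the axial 3β-alcohol.

Step 15
Reactants: 23 9β-{[tert-butyl(dimethyl)silyl]oxy}-3β-hydroxy-10βH-eremophil-11-en-8-one; 24 tiglic acid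
Product: 25 9β-{[tert-butyl(dimethyl)silyl]oxy}-3α-[(E)-2-methylbut-2-enoyloxy]-10βH-eremophil-11-en-8-one
Conditions: PPh3, DIAD, toluene, 0 °C → rt
Reagents that add atoms: none
Why: Mitsunobu esterification inverts C3, the carboxylate entering along the same equatorial trajectory as the hydride of step 14, and so installs the tiglate directly as the equatorial 3α-ester with the E alkene untouched.

Step 16
Reactants: 25 9β-{[tert-butyl(dimethyl)silyl]oxy}-3α-[(E)-2-methylbut-2-enoyloxy]-10βH-eremophil-11-en-8-one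
Product: 26 9β-hydroxy-3α-[(E)-2-methylbut-2-enoyloxy]-10βH-eremophil-11-en-8-one
Conditions: HF·pyridine, THF/pyridine, 0 °C → rt
Reagents that add atoms: none
Why: Fluoride cleavage of the silyl ether under mildly acidic conditions avoids the base that could move the C11 alkene into conjugation or epimerize C7 and C9.

Step 17
Reactants: 26 9β-hydroxy-3α-[(E)-2-methylbut-2-enoyloxy]-10βH-eremophil-11-en-8-one; 27 senecioic acid
Product: 28 (3R,4R,5R,7R,9R,10S)-3-[(E)-2-methylbut-2-enoyloxy]-9-(3-methylbut-2-enoyloxy)eremophil-11-en-8-one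
Conditions: DCC, DMAP (cat.), CH2Cl2, 0 °C → rt
Reagents that add atoms: none
Why: Steglich esterification acylates the only free hydroxyl under near-neutral conditions, which avoids the ketene pathway that deconjugates senecioyl chloride and spares the base-sensitive β,γ-unsaturated ketone.

## Compound list

1 | 3,4-dimethylanisole (4-methoxy-1,2-dimethylbenzene) | COc1ccc(C)c(C)c1 | starting material
2 | (2-methoxy-4,5-dimethylphenyl)lithium | [Li]c1cc(C)c(C)cc1OC | intermediate
3 | lithium trimethoxy(2-methoxy-4,5-dimethylphenyl)borate | [Li+].CO[B-](OC)(OC)c1cc(C)c(C)cc1OC | intermediate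
4 | 2-methoxy-4,5-dimethylphenol | COc1cc(C)c(C)cc1O | intermediate
5 | phenyl vinyl sulfide | C=CSc1ccccc1 | starting material
6 | 6,6-dimethoxy-3,4-dimethylcyclohexa-2,4-dien-1-one | COC1(OC)C=C(C)C(C)=CC1=O | intermediate
7 | rac-3,3-dimethoxy-5,6-dimethyl-7-(phenylsulfanyl)bicyclo[2.2.2]oct-5-en-2-one (sulfide syn to the C5=C6 bridge; one enantiomer drawn) | O=C1C(OC)(OC)[C@H]2C[C@H](Sc3ccccc3)[C@@H]1C(C)=C2C | intermediate
8 | rac-(1R,4S)-3,3-dimethoxy-5,6-dimethylbicyclo[2.2.2]oct-5-en-2-one (one enantiomer drawn) | O=C1C(OC)(OC)[C@H]2CC[C@@H]1C(C)=C2C | intermediate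
9 | meso-(1R,4S)-5,6-dimethylbicyclo[2.2.2]oct-5-ene-2,3-dione | O=C1C(=O)[C@H]2CC[C@@H]1C(C)=C2C | intermediate
10 | (1R,3S,4S)-3-hydroxy-5,6-dimethylbicyclo[2.2.2]oct-5-en-2-one (hydroxyl on the ethano face) | O=C1[C@@H](O)[C@H]2CC[C@@H]1C(C)=C2C | intermediate
11 | 3-methylbut-3-en-2-one | CC(=O)C(C)=C | starting material
12 | (E)-N'-(3-methylbut-3-en-2-ylidene)-2,4,6-tri(propan-2-yl)benzenesulfonohydrazide | C=C(C)/C(C)=N/NS(=O)(=O)c1c(C(C)C)cc(C(C)C)cc1C(C)C | intermediate
13 | (3-methylbuta-1,3-dien-2-yl)lithium | [Li]C(=C)C(C)=C | intermediate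
14 | (1R,2S,3S,4S)-5,6-dimethyl-2-(3-methylbuta-1,3-dien-2-yl)bicyclo[2.2.2]oct-5-ene-2,3-diol (cis-diol, both hydroxyls on the ethano face) | C=C(C)C(=C)[C@]1(O)[C@@H](O)[C@H]2CC[C@@H]1C(C)=C2C | intermediate
15 | (1S,3S,4R)-3-hydroxy-5,6-dimethyl-3-(3-methylbuta-1,3-dien-2-yl)bicyclo[2.2.2]oct-5-en-2-one | C=C(C)C(=C)[C@]1(O)C(=O)[C@H]2CC[C@@H]1C(C)=C2C | intermediate
16 | (1R,2S,3R,4S)-5,6-dimethyl-2-(3-methylbuta-1,3-dien-2-yl)bicyclo[2.2.2]oct-5-ene-2,3-diol (trans-diol, secondary hydroxyl on the alkene face) | C=C(C)C(=C)[C@]1(O)[C@H](O)[C@H]2CC[C@@H]1C(C)=C2C | intermediate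
17 | (1R,2S,3R,4S)-3-{[tert-butyl(dimethyl)silyl]oxy}-5,6-dimethyl-2-(3-methylbuta-1,3-dien-2-yl)bicyclo[2.2.2]oct-5-en-2-ol | C=C(C)C(=C)[C@]1(O)[C@H](O[Si](C)(C)C(C)(C)C)[C@H]2CC[C@@H]1C(C)=C2C | intermediate
18 | potassium alkoxide of 17 | C=C(C)C(=C)[C@]1([O-])[C@H](O[Si](C)(C)C(C)(C)C)[C@H]2CC[C@@H]1C(C)=C2C.[K+] | intermediate
19 | potassium 9β-{[tert-butyl(dimethyl)silyl]oxy}-10βH-eremophila-3,7,11-trien-8-olate | [K+].[O-]C1=C(C(C)=C)C[C@@]2(C)[C@H](CCC=C2C)[C@H]1O[Si](C)(C)C(C)(C)C | intermediate
20 | 9β-{[tert-butyl(dimethyl)silyl]oxy}-10βH-eremophila-3,11-dien-8-one (5β-methyl, 7β-isopropenyl) | C=C(C)[C@H]1C[C@@]2(C)[C@H](CCC=C2C)[C@@H](O[Si](C)(C)C(C)(C)C)C1=O | intermediate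
21 | 9β-{[tert-butyl(dimethyl)silyl]oxy}-3β,4β-epoxy-10βH-eremophil-11-en-8-one | C=C(C)[C@H]1C[C@@]2(C)[C@H](CC[C@@H]3O[C@]23C)[C@@H](O[Si](C)(C)C(C)(C)C)C1=O | intermediate
22 | 9β-{[tert-butyl(dimethyl)silyl]oxy}-10βH-eremophil-11-ene-3,8-dione (4β-methyl) | C=C(C)[C@H]1C[C@@]2(C)[C@H](CCC(=O)[C@@H]2C)[C@@H](O[Si](C)(C)C(C)(C)C)C1=O | intermediate
23 | 9β-{[tert-butyl(dimethyl)silyl]oxy}-3β-hydroxy-10βH-eremophil-11-en-8-one | C=C(C)[C@H]1C[C@@]2(C)[C@H](CC[C@H](O)[C@@H]2C)[C@@H](O[Si](C)(C)C(C)(C)C)C1=O | intermediate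
24 | tiglic acid, (E)-2-methylbut-2-enoic acid | OC(=O)/C(C)=C/C | starting material
25 | 9β-{[tert-butyl(dimethyl)silyl]oxy}-3α-[(E)-2-methylbut-2-enoyloxy]-10βH-eremophil-11-en-8-one | C=C(C)[C@H]1C[C@@]2(C)[C@H](CC[C@@H](OC(=O)/C(C)=C/C)[C@@H]2C)[C@@H](O[Si](C)(C)C(C)(C)C)C1=O | intermediate
26 | 9β-hydroxy-3α-[(E)-2-methylbut-2-enoyloxy]-10βH-eremophil-11-en-8-one | C=C(C)[C@H]1C[C@@]2(C)[C@H](CC[C@@H](OC(=O)/C(C)=C/C)[C@@H]2C)[C@@H](O)C1=O | intermediate
27 | senecioic acid, 3-methylbut-2-enoic acid | CC(C)=CC(=O)O | starting material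
28 | (3R,4R,5R,7R,9R,10S)-3-[(E)-2-methylbut-2-enoyloxy]-9-(3-methylbut-2-enoyloxy)eremophil-11-en-8-one (CNP0375730.1) | C=C(C)[C@H]1C[C@@]2(C)[C@H](CC[C@@H](OC(=O)/C(C)=C/C)[C@@H]2C)[C@@H](OC(=O)C=C(C)C)C1=O | target

## Step count and risks

Total steps: 17. Longest linear sequence: 16 (steps 1–5 and 7–17, from 1 to 28); step 6 is a one-step side branch.

Steps most likely to fail:

1. Step 12 (with its follow-up, step 13). The ring alkene is shielded on both faces (the C5 methyl on one, ring B on the other), so the peracid may attack the isopropenyl group instead. The epoxide may also rearrange by ring contraction or methyl shift rather than by hydride shift. The fallback sets out from 20 and returns at 22. A Schenck ene reaction with singlet oxygen (O2, rose bengal, visible light, CH2Cl2/MeOH, 0 °C) discriminates strongly between tri- and 1,1-disubstituted alkenes. It should abstract a C15 hydrogen (geminal to the bulky C5) and give the allylic hydroperoxide 9β-silyloxy-3-hydroperoxy-10βH-eremophila-4(15),11-dien-8-one F1. Kornblum–DeLaMare dehydration (Ac2O, pyridine) would convert it into the α-methylene ketone 9β-silyloxy-10βH-eremophila-4(15),11-diene-3,8-dione F2. Conjugate reduction with [(Ph3P)CuH]6 and protonation at C4 would give 22.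

2. Step 15. At the axial, 1,3-diaxially compressed carbinol, anti-periplanar elimination to the C2 or C3 alkene, or acylation with retention, may outrun the SN2 inversion. The fallback sets out from 22 and returns at 25. Meerwein–Ponndorf–Verley reduction under equilibrating conditions (Al(OiPr)3, i-PrOH, toluene, 60 °C) would give the thermodynamically preferred equatorial alcohol, 9β-silyloxy-3α-hydroxy-10βH-eremophil-11-en-8-one F3; the C8 ketone, flanked by two substituted carbons, should react much more slowly. F3 would then be esterified with retention (24, DCC, DMAP) to give 25.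

3. Step 5. The catalyst may discriminate poorly between the two enantiotopic carbonyl groups, or reduction may run on to the diol, and the labile α-hydroxy ketone could erode in enantiomeric purity through its enediol. The fallback sets out from 9 and returns at 10. NaBH4 (MeOH, −20 °C) would give the meso cis-diol meso-(1R,2R,3S,4S)-5,6-dimethylbicyclo[2.2.2]oct-5-ene-2,3-diol F4. Lipase-catalysed desymmetrizing acetylation (immobilized Candida antarctica lipase B, vinyl acetate) would give the monoacetate F5. IBX oxidation of the remaining hydroxyl would give the O-acetyl derivative of 10, the acetoxy ketone F6. Lipase-catalysed hydrolysis at pH 7 would then release 10.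

## Further compounds

F1 | step 12 | 9β-{[tert-butyl(dimethyl)silyl]oxy}-3-hydroperoxy-10βH-eremophila-4(15),11-dien-8-one (either C3 epimer) | C=C(C)[C@H]1C[C@@]2(C)[C@H](CCC(OO)C2=C)[C@@H](O[Si](C)(C)C(C)(C)C)C1=O
F2 | step 12 | 9β-{[tert-butyl(dimethyl)silyl]oxy}-10βH-eremophila-4(15),11-diene-3,8-dione | C=C(C)[C@H]1C[C@@]2(C)[C@H](CCC(=O)C2=C)[C@@H](O[Si](C)(C)C(C)(C)C)C1=O
F3 | step 15 | 9β-{[tert-butyl(dimethyl)silyl]oxy}-3α-hydroxy-10βH-eremophil-11-en-8-one | C=C(C)[C@H]1C[C@@]2(C)[C@H](CC[C@@H](O)[C@@H]2C)[C@@H](O[Si](C)(C)C(C)(C)C)C1=O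
F4 | step 5 | meso-(1R,2R,3S,4S)-5,6-dimethylbicyclo[2.2.2]oct-5-ene-2,3-diol | O[C@H]1[C@@H](O)[C@H]2CC[C@@H]1C(C)=C2C
F5 | step 5 | monoacetate of F4 (acetate on the carbinol carbon that becomes C3 of 10) | O[C@H]1[C@@H](OC(C)=O)[C@H]2CC[C@@H]1C(C)=C2C
F6 | step 5 | O-acetyl derivative of 10 | O=C1[C@@H](OC(C)=O)[C@H]2CC[C@@H]1C(C)=C2C
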